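## Retrosynthetic overview

1. Longipinane numbering is used. The cyclohexenone is C1(=O)–C2=C3(CH3)–C4–C10(CH3)–C11, the cyclobutane is C4–C5–C11–C10, and the seven-membered ring is C4–C5–C6(CH3)2–C7(O)–C8–C9(O)–C10.
2. The O-9 senecioate comes off first (Steglich). The O-7 isovalerate and the C9 carbinol go back together to a 7-hydroxy-9-ketone (Evans–Tishchenko). C2=C3 is opened (intramolecular HWE) to a bicyclo[4.1.1]octan-2-one with an acyl group on C4 and a ketophosphonate on C11.
3. Enabling feature: in the seven-membered ring, the carbonyl-level C9 sits on the methyl-bearing quaternary C10 of the cyclobutane. C10 lies between C4–H and C11–H, each alpha to a carbonyl-level carbon (C3, C1). A retro 1,2-acyl shift of C9 (C10 to C4) plus a retro acyl-radical addition at C11 gives a cis-fused bicyclo[4.2.0]oct-7-en-2-one and an aldehyde.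
4. This cyclobutene is the [2+2] photoadduct of propyne and an (R)-5-silyloxy-4,4-dimethyl-2-(thioester)cyclohexenone. The enone comes from 4,4-dimethylcyclohexenone by dehydrogenation and asymmetric conjugate borylation.
5. Ring order: six-membered carbocycle (purchased), then cyclobutene, then six-to-seven ring expansion (fused to bridged), then cyclohexenone.

Key step: step 7

Assumption: (R)-DTBM-SEGPHOS is taken to give the (R)-boronate in step 2. If the sense of induction is the opposite, the (S)-ligand is used.

## Route

Step 1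
Reactants: 1 4,4-dimethylcyclohex-2-en-1-one
Product: 2 4,4-dimethylcyclohexa-2,5-dien-1-one
Conditions: DDQ, 1,4-dioxane, reflux
Reagents that add atoms: none
Why: Quinone dehydrogenation of the enone through its dienol gives the cross-conjugated dienone, which cannot aromatise because C4 is quaternary; no stereocentre is formed.

Step 2
Reactants: 2 4,4-dimethylcyclohexa-2,5-dien-1-one
Product: 4 (R)-5-hydroxy-4,4-dimethylcyclohex-2-en-1-one, via boronate 3 (not isolated)
Conditions: B2pin2 (1.0 equiv), CuCl (3 mol%), NaOtBu (3 mol%), (R)-DTBM-SEGPHOS (3 mol%), MeOH (2 equiv), THF, 0 °C; then NaBO3·4H2O, THF/H2O, 25 °C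
Reagents that add atoms: bis(pinacolato)diboron, CC1(C)OB(OC1(C)C)B1OC(C)(C)C(C)(C)O1; sodium perborate, [Na+].[O-]OB=O
Why: In this copper-catalysed enantioselective conjugate borylation the ligand-bound Cu–Bpin species selects one face of one of the two equivalent enone arms and so sets the future C7, the mono-adduct is more hindered and less electrophilic than 2, and the perborate oxidation of the C–B bond goes with retention.

Step 3
Reactants: 4 (R)-5-hydroxy-4,4-dimethylcyclohex-2-en-1-one
Product: 5 (R)-5-[(tert-butyldimethylsilyl)oxy]-4,4-dimethylcyclohex-2-en-1-one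
Conditions: TBSOTf, 2,6-lutidine, CH2Cl2, −78 to 0 °C
Reagents that add atoms: tert-butyldimethylsilyl triflate, CC(C)(C)[Si](C)(C)OS(=O)(=O)C(F)(F)F
Why: O-Silylation of the hindered secondary alcohol with the silyl triflate and a non-nucleophilic base avoids beta-elimination back to 2 and leaves the stereocentre untouched.

Step 4
Reactants: 5 (R)-5-[(tert-butyldimethylsilyl)oxy]-4,4-dimethylcyclohex-2-en-1-one
Product: 6 (R)-5-[(tert-butyldimethylsilyl)oxy]-2-iodo-4,4-dimethylcyclohex-2-en-1-one
Conditions: I2, pyridine, CH2Cl2, 25 °C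
Reagents that add atoms: iodine, II
Why: This alpha-iodination of an enone runs by the addition–iodination–elimination (Baylis–Hillman-type) mechanism and functionalises only the alpha-vinylic position.

Step 5
Reactants: 6 (R)-5-[(tert-butyldimethylsilyl)oxy]-2-iodo-4,4-dimethylcyclohex-2-en-1-one
Product: 7 S-ethyl (R)-4-[(tert-butyldimethylsilyl)oxy]-3,3-dimethyl-6-oxocyclohex-1-ene-1-carbothioate
Conditions: CO (1 atm), EtSH (1.1 equiv), Pd(OAc)2 (5 mol%), Xantphos (6 mol%), Et3N, THF, 50 °C
Reagents that add atoms: carbon monoxide, [C-]#[O+]; ethanethiol, CCS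
Why: In this palladium-catalysed thiocarbonylation of a vinyl iodide, oxidative addition, CO insertion and thiolysis of the acyl-palladium species give the thioester, and the neopentyl beta-carbon holds back thia-Michael addition.

Step 6
Reactants: 7 S-ethyl (R)-4-[(tert-butyldimethylsilyl)oxy]-3,3-dimethyl-6-oxocyclohex-1-ene-1-carbothioate; 8 propyne
Product: 9 S-ethyl (1S,4R,6S)-4-[(tert-butyldimethylsilyl)oxy]-5,5,8-trimethyl-2-oxobicyclo[4.2.0]oct-7-ene-1-carbothioate (cis-fused, cyclobutene anti to the silyloxy group)
Conditions: 8 (excess, condensed), CH2Cl2, hν (366 nm), −40 °C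
Reagents that add atoms: none
Why: In this enone–alkyne [2+2] photocycloaddition through the triplet enone the first bond joins the hindered beta-carbon to the unsubstituted alkyne terminus (more substituted vinyl radical, doubly stabilised alpha-radical), which places the methyl-bearing carbon next to the quaternary centre; propyne approaches anti to the silyloxy group and a cyclobutene can only be cis-fused, so C5 and the quaternary C4 follow from C7.

Step 7
Reactants: 9 S-ethyl (1S,4R,6S)-4-[(tert-butyldimethylsilyl)oxy]-5,5,8-trimethyl-2-oxobicyclo[4.2.0]oct-7-ene-1-carbothioate; 10 diethyl (2-oxoethyl)phosphonate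
Product: 13 S-ethyl (1S,4R,6R,7S,8R)-4-[(tert-butyldimethylsilyl)oxy]-8-[(diethoxyphosphoryl)acetyl]-1,5,5-trimethyl-2-oxobicyclo[4.1.1]octane-7-carbothioate (both acyl side chains on the cyclobutane face opposite the four-carbon bridge), via adduct radical 11 (not isolated), via ring-expanded radical 12 (not isolated)
Conditions: (nBu4N)4[W10O32] (2 mol%), 10 (5 equiv), MeCN, 390 nm LEDs, 25 °C, argon
Reagents that add atoms: none
Why: Proposed new method: excited decatungstate abstracts the formyl hydrogen of 10, the nucleophilic acyl radical adds to the unsubstituted carbon (C11) of the strained cyclobutene, and the tertiary C10 radical 11 attacks the adjacent ring carbonyl C9 to give a cyclopropyloxy radical that opens by scission of C4–C9, so that C9 moves from C4 to C10 before the thioester-stabilised C4 radical 12 takes hydrogen back from the reduced polyoxometalate. The closest known reaction types are the decatungstate hydroacylation of electron-poor alkenes and the Dowd–Beckwith one-carbon ring expansion of 2-(halomethyl) beta-keto esters; what is new is their merger and the fused-to-bridged outcome at a cyclobutyl radical. The only ring event is the 3-exo-trig closure onto C=O followed by beta-scission, which enlarges the six-membered ring C4–C5–C6–C7–C8–C9 to the seven-membered ring C4–C5–C6–C7–C8–C9–C10 and turns the bicyclo[4.2.0]octene into a bicyclo[4.1.1]octane. C11 is set by attack on the convex face, anti to the C6 branch on C5; C10 is set because C9 can only cross on the face on which C4 holds it, which leaves the methyl group on the other face; C4 is set by the hydrogen transfer, is epimerisable and is corrected in step 9. The step needs addition at C11 (the methyl group makes the alternative attack hindered and its radical secondary), migration of the ketone and not of the thioester carbonyl (thioester carbonyls accept alkyl radicals far more slowly, and a shift of the new acyl group from C11 would give an unstabilised secondary radical and is reversible), and no early quenching of 11. This last point rests on polarity: the nucleophilic radical 11 is a poor partner for hydrogen back-donation and the electrophilic radical 12 a good one, and the gain in radical stabilisation pays for the added strain of the bridged skeleton.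

Step 8
Reactants: 13 S-ethyl 4-[(tert-butyldimethylsilyl)oxy]-8-[(diethoxyphosphoryl)acetyl]-1,5,5-trimethyl-2-oxobicyclo[4.1.1]octane-7-carbothioate
Product: 14 diethyl {2-[7-acetyl-4-[(tert-butyldimethylsilyl)oxy]-1,5,5-trimethyl-2-oxobicyclo[4.1.1]octan-8-yl]-2-oxoethyl}phosphonate (configuration as in 13)
Conditions: MeZnCl (3 equiv), PdCl2(PPh3)2 (5 mol%), THF/toluene, 25 °C
Reagents that add atoms: methylzinc chloride, C[Zn]Cl
Why: The Fukuyama coupling turns only the thioester into the methyl ketone, because palladium inserts into the acyl–sulfur bond and the organozinc halide is inert to the ketones and the phosphonate.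

Step 9
Reactants: 14 diethyl {2-[7-acetyl-4-[(tert-butyldimethylsilyl)oxy]-1,5,5-trimethyl-2-oxobicyclo[4.1.1]octan-8-yl]-2-oxoethyl}phosphonate
Product: 15 (4R,5S,7R,10R,11R)-7-[(tert-butyldimethylsilyl)oxy]longipin-2-ene-1,9-dione
Conditions: LiCl, DBU, MeCN, 25 to 50 °C
Reagents that add atoms: none
Why: In this intramolecular Horner–Wadsworth–Emmons reaction (Masamune–Roush conditions) only the phosphonate-activated CH2 can be the nucleophile and only the methyl ketone is within reach, which fixes C1 as the carbonyl and C3 as the methyl-bearing carbon; C4 and C11 equilibrate under DBU, only the cis-1,3 isomer can close, and closure locks both centres.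

Step 10
Reactants: 15 (4R,5S,7R,10R,11R)-7-[(tert-butyldimethylsilyl)oxy]longipin-2-ene-1,9-dione
Product: 16 (4R,5S,7R,10R,11R)-7-hydroxylongipin-2-ene-1,9-dione
Conditions: HF·pyridine, THF, 0 to 25 °C
Reagents that add atoms: none
Why: Desilylation with a mildly acidic fluoride source frees the beta-hydroxy ketone without the base-induced retro-aldol or elimination pathways.

Step 11
Reactants: 16 (4R,5S,7R,10R,11R)-7-hydroxylongipin-2-ene-1,9-dione; 17 3-methylbutanal
Product: 18 (4R,5S,7R,9R,10R,11R)-9-hydroxy-1-oxolongipin-2-en-7-yl 3-methylbutanoate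
Conditions: 17 (5 equiv), SmI2 (0.3 equiv, premixed with 17), THF, −10 °C
Reagents that add atoms: none
Why: In the Evans–Tishchenko reduction the hemiacetal of O-7 with 17 and the C9 ketone bind to trivalent samarium and the hemiacetal hydride is delivered to the ketone face syn to O-7, which gives the 1,3-anti C9 alcohol, leaves the isovalerate on O-7 and spares the enone, which has no neighbouring hydroxyl group.

Step 12
Reactants: 18 (4R,5S,7R,9R,10R,11R)-9-hydroxy-1-oxolongipin-2-en-7-yl 3-methylbutanoate; 19 3-methylbut-2-enoic acid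
Product: 20 (4R,5S,7R,9R,10R,11R)-7-(3-methylbutanoyloxy)-9-(3-methylbut-2-enoyloxy)longipin-2-en-1-one (CNP0335239.1)
Conditions: 19, N,N'-dicyclohexylcarbodiimide, DMAP (cat.), CH2Cl2, 25 °C
Reagents that add atoms: none
Why: Steglich esterification acylates the remaining C9 alcohol with retention and avoids the vinylketene pathway of the acid chloride that would deconjugate the senecioate.

## Compound list

1 | 4,4-dimethylcyclohex-2-en-1-one | CC1(C)CCC(=O)C=C1 | starting material
2 | 4,4-dimethylcyclohexa-2,5-dien-1-one | CC1(C)C=CC(=O)C=C1 | intermediate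
3 | (R)-4,4-dimethyl-5-(4,4,5,5-tetramethyl-1,3,2-dioxaborolan-2-yl)cyclohex-2-en-1-one | O=C1C[C@@H](B2OC(C)(C)C(C)(C)O2)C(C)(C)C=C1 | intermediate
4 | (R)-5-hydroxy-4,4-dimethylcyclohex-2-en-1-one | O=C1C[C@@H](O)C(C)(C)C=C1 | intermediate
5 | (R)-5-[(tert-butyldimethylsilyl)oxy]-4,4-dimethylcyclohex-2-en-1-one | O=C1C[C@@H](O[Si](C)(C)C(C)(C)C)C(C)(C)C=C1 | intermediate
6 | (R)-5-[(tert-butyldimethylsilyl)oxy]-2-iodo-4,4-dimethylcyclohex-2-en-1-one | O=C1C[C@@H](O[Si](C)(C)C(C)(C)C)C(C)(C)C=C1I | intermediate
7 | S-ethyl (R)-4-[(tert-butyldimethylsilyl)oxy]-3,3-dimethyl-6-oxocyclohex-1-ene-1-carbothioate | O=C1C[C@@H](O[Si](C)(C)C(C)(C)C)C(C)(C)C=C1C(=O)SCC | intermediate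
8 | propyne | CC#C | starting material
9 | S-ethyl (1S,4R,6S)-4-[(tert-butyldimethylsilyl)oxy]-5,5,8-trimethyl-2-oxobicyclo[4.2.0]oct-7-ene-1-carbothioate | O=C1C[C@@H](O[Si](C)(C)C(C)(C)C)C(C)(C)[C@@H]2C=C(C)[C@]12C(=O)SCC | intermediate
10 | diethyl (2-oxoethyl)phosphonate | O=CCP(=O)(OCC)OCC | starting material
11 | adduct radical (tertiary cyclobutyl radical at C10, fused skeleton) | O=C1C[C@@H](O[Si](C)(C)C(C)(C)C)C(C)(C)[C@@H]2[C@@H](C(=O)CP(=O)(OCC)OCC)[C](C)[C@]12C(=O)SCC | intermediate
12 | ring-expanded radical (thioester-stabilised radical at C4, bridged skeleton) | O=C1C[C@@H](O[Si](C)(C)C(C)(C)C)C(C)(C)[C@@H]2[C@@H](C(=O)CP(=O)(OCC)OCC)[C@@]1(C)[C]2C(=O)SCC | intermediate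
13 | S-ethyl (1S,4R,6R,7S,8R)-4-[(tert-butyldimethylsilyl)oxy]-8-[(diethoxyphosphoryl)acetyl]-1,5,5-trimethyl-2-oxobicyclo[4.1.1]octane-7-carbothioate | O=C1C[C@@H](O[Si](C)(C)C(C)(C)C)C(C)(C)[C@@H]2[C@@H](C(=O)CP(=O)(OCC)OCC)[C@@]1(C)[C@H]2C(=O)SCC | intermediate
14 | diethyl {2-[7-acetyl-4-[(tert-butyldimethylsilyl)oxy]-1,5,5-trimethyl-2-oxobicyclo[4.1.1]octan-8-yl]-2-oxoethyl}phosphonate | O=C1C[C@@H](O[Si](C)(C)C(C)(C)C)C(C)(C)[C@@H]2[C@@H](C(=O)CP(=O)(OCC)OCC)[C@@]1(C)[C@H]2C(C)=O | intermediate
15 | (4R,5S,7R,10R,11R)-7-[(tert-butyldimethylsilyl)oxy]longipin-2-ene-1,9-dione | O=C1C[C@@H](O[Si](C)(C)C(C)(C)C)C(C)(C)[C@@H]2[C@H]3C(=O)C=C(C)[C@@H]2[C@]31C | intermediate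
16 | (4R,5S,7R,10R,11R)-7-hydroxylongipin-2-ene-1,9-dione | O=C1C[C@@H](O)C(C)(C)[C@@H]2[C@H]3C(=O)C=C(C)[C@@H]2[C@]31C | intermediate
17 | 3-methylbutanal | CC(C)CC=O | starting material
18 | (4R,5S,7R,9R,10R,11R)-9-hydroxy-1-oxolongipin-2-en-7-yl 3-methylbutanoate | O[C@@H]1C[C@@H](OC(=O)CC(C)C)C(C)(C)[C@@H]2[C@H]3C(=O)C=C(C)[C@@H]2[C@]31C | intermediate
19 | 3-methylbut-2-enoic acid | CC(C)=CC(=O)O | starting material
20 | (4R,5S,7R,9R,10R,11R)-7-(3-methylbutanoyloxy)-9-(3-methylbut-2-enoyloxy)longipin-2-en-1-one | CC(C)=CC(=O)O[C@@H]1C[C@@H](OC(=O)CC(C)C)C(C)(C)[C@@H]2[C@H]3C(=O)C=C(C)[C@@H]2[C@]31C | target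

## Step count and risks

Total step count: 12. Longest linear sequence: 12 steps (from 1).

**Step 7 (labelled).**
- Possible failures: slow addition of the acyl radical to the unactivated cyclobutene, hydrogen abstraction from the allylic methyl group, or hydrogen transfer to the tertiary radical before the acyl shift.
- Fallback (known chemistry, the events are separated), setting out from 9. The acyl xanthate S-[(diethoxyphosphoryl)acetyl] O-ethyl carbonodithioate F1 is made from (diethoxyphosphoryl)acetyl chloride and potassium O-ethyl xanthate.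
- It is added across the cyclobutene by visible-light xanthate group transfer to give the tertiary xanthate adduct F2. The configuration at the sulfur-bearing carbon is of no consequence.
- Slow addition of Bu3SnH and AIBN to F2 in refluxing benzene at high dilution, the classical tin hydride Dowd–Beckwith protocol, then performs the ring expansion and reduction. The route is rejoined at 13.

**Step 6.**
- Possible failures: regiochemical leakage in the closure of the biradical, and secondary photoreaction (acyl shift) of the beta,gamma-unsaturated ketone product.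
- Fallback, setting out from 7. Photocycloaddition with allene, whose head-to-head orientation is well established, gives the methylidenecyclobutane S-ethyl (4R)-4-[(tert-butyldimethylsilyl)oxy]-5,5-dimethyl-8-methylidene-2-oxobicyclo[4.2.0]octane-1-carbothioate F3.
- RhCl3·3H2O in ethanol at 70 °C then moves the double bond into the four-membered ring. It can only move toward C11, since C4 is quaternary. The route is rejoined at 9.

**Step 11.**
- Possible failures: the samarium-bound hemiacetal fails to reach the ketone within the seven-membered ring, the ring opens by retro-aldol, or the enone is reduced by the divalent samarium.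
- Fallback, setting out from 16. Hydroxyl-directed Evans–Saksena reduction with Me4NBH(OAc)3 in MeCN/AcOH gives the anti diol (4R,5S,7R,9R,10R,11R)-7,9-dihydroxylongipin-2-en-1-one F4.
- Steglich acylation of the less hindered C9 hydroxyl with one equivalent of 19 gives the mono-senecioate (4R,5S,7R,9R,10R,11R)-7-hydroxy-1-oxolongipin-2-en-9-yl 3-methylbut-2-enoate F5.
- 3-Methylbutanoyl chloride with pyridine and DMAP then acylates O-7. The route is rejoined at 20.

## Further compounds

F1 | step 7 | S-[(diethoxyphosphoryl)acetyl] O-ethyl carbonodithioate | CCOC(=S)SC(=O)CP(=O)(OCC)OCC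
F2 | step 7 | S-ethyl 4-[(tert-butyldimethylsilyl)oxy]-7-[(diethoxyphosphoryl)acetyl]-8-[(ethoxycarbonothioyl)sulfanyl]-5,5,8-trimethyl-2-oxobicyclo[4.2.0]octane-1-carbothioate | O=C1C[C@@H](O[Si](C)(C)C(C)(C)C)C(C)(C)[C@@H]2[C@@H](C(=O)CP(=O)(OCC)OCC)[C@](C)(SC(=S)OCC)[C@]12C(=O)SCC
F3 | step 6 | S-ethyl (4R)-4-[(tert-butyldimethylsilyl)oxy]-5,5-dimethyl-8-methylidene-2-oxobicyclo[4.2.0]octane-1-carbothioate (cis-fused, anti to the silyloxy group) | O=C1C[C@@H](O[Si](C)(C)C(C)(C)C)C(C)(C)[C@@H]2CC(=C)[C@]12C(=O)SCC
F4 | step 11 | (4R,5S,7R,9R,10R,11R)-7,9-dihydroxylongipin-2-en-1-one | O[C@@H]1C[C@@H](O)C(C)(C)[C@@H]2[C@H]3C(=O)C=C(C)[C@@H]2[C@]31C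
F5 | step 11 | (4R,5S,7R,9R,10R,11R)-7-hydroxy-1-oxolongipin-2-en-9-yl 3-methylbut-2-enoate | CC(C)=CC(=O)O[C@@H]1C[C@@H](O)C(C)(C)[C@@H]2[C@H]3C(=O)C=C(C)[C@@H]2[C@]31C
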